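**Plan**
1. Retrosynthetic cuts: first the formyl C–C-2 bond of the ring (Vilsmeier–Haack), then the side-chain bond C-5′–C-6′ (Ni–H hydroalkylation of an α-olefin with a C14 iodide), then C-1′–C-2′ (Grignard addition to the formyl carbon of pyrrole-2-carbaldehyde, which becomes C-1′).
2. Forward: C4 Grignard reagent plus pyrrole-2-carbaldehyde gives a carbinol; hydride deoxygenation through the 1-azafulvene gives 2-(pent-4-enyl)pyrrole; union with 1-iodotetradecane at the terminal alkene carbon gives 2-nonadecylpyrrole; formylation at the free α-carbon gives the target. The pyrrole ring is bought, not built.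
3. Enabling feature: the side chain is unbranched and heteroatom-free, so C-5′ can be the unsubstituted terminus of a pent-4-enyl group on the pyrrole α-carbon. Anti-Markovnikov Ni–H insertion puts the metal on exactly this carbon, four sp3 carbons away from the ring and its N–H, and the alkene is used up without leaving a helper group.
4. Only helper: the carbinol OH on C-1′, removed through the ring itself (N-1/C-2/exocyclic C-1′ azafulvene). No protecting group is used.
5. Stereochemistry: the target has no stereocentre and no stereogenic double bond; the carbinol centre of 4 is racemic and is erased in step 2.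

Key step: step 3

Remark: the target is achiral, so its SMILES needs no stereodescriptors; locants 1′–19′ number the side chain starting at the ring.

**Step 1**
Reactants: 1 1H-pyrrole-2-carbaldehyde; 2 but-3-en-1-ylmagnesium bromide
Product: 4 racemic 1-(1H-pyrrol-2-yl)pent-4-en-1-ol, via bis(bromomagnesium) salt 3 (not isolated)
Conditions: 2 (2.3 equiv, THF solution), THF, 0 °C to rt; then cold H2O, extraction without acid; used crude
Reagents that add atoms: none
Why: Grignard 1,2-addition, in which the first equivalent of 2 removes the N–H proton (but-1-ene is lost) and the second adds to the formyl carbon, which becomes side-chain C-1′; the new carbinol centre forms racemic and is erased in step 2.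

**Step 2**
Reactants: 4 racemic 1-(1H-pyrrol-2-yl)pent-4-en-1-ol
Product: 6 2-(pent-4-en-1-yl)-1H-pyrrole, via azafulvene 5 (not isolated)
Conditions: NaBH4 (excess), i-PrOH, reflux, under N2
Reagents that add atoms: none
Why: Hydride deoxygenation of a 2-pyrrolylcarbinol (the second stage of the borohydride reduction of 2-acylpyrroles to 2-alkylpyrroles), in which loss of water across N-1/C-2/C-1′ gives the 1-azafulvene 5, which takes up hydride at the exocyclic carbon and regains the aromatic ring, while the isolated terminal alkene is inert to borohydride.

**Step 3**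
Reactants: 6 2-(pent-4-en-1-yl)-1H-pyrrole; 7 1-iodotetradecane
Product: 8 2-nonadecyl-1H-pyrrole
Conditions: 7 (1.5 equiv), NiBr2·diglyme (10 mol %), 4,4′-di-tert-butyl-2,2′-bipyridine (12 mol %), (EtO)2MeSiH (2.5 equiv), Na2CO3 (2 equiv), DMA, 25 °C, under N2
Reagents that add atoms: none
Why: A ligated Ni–H, formed from the nickel halide, the silane and carbonate, should insert the monosubstituted alkene of 6 anti-Markovnikov to give a primary alkyl–nickel at side-chain C-5′; iodine-atom abstraction from 7 gives the tetradecyl radical, which is captured at nickel, and C(sp3)–C(sp3) reductive elimination forms the C-5′–C-6′ bond. The closest known reaction type is the Ni–H-catalysed reductive hydroalkylation of unactivated α-olefins with primary alkyl iodides. No ring is closed and no stereocentre is created. The step needs linear (anti-Markovnikov) regioselectivity and no migration of nickel along the chain; the terminal, monosubstituted C=C and the faster coupling of the primary alkyl–nickel should secure both, since capture at the primary position outruns chain walking towards C-1′. Chemoselectivity towards the pyrrole is secured by the four sp3 carbons between ring and alkene and by the weak carbonate base, which leaves the N–H of the 2-alkylpyrrole untouched so that N-alkylation by 7 is not expected.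

**Step 4**
Reactants: 8 2-nonadecyl-1H-pyrrole
Product: 10 5-nonadecyl-1H-pyrrole-2-carbaldehyde, via iminium salt 9 (not isolated)
Conditions: POCl3 (1.1 equiv), DMF (1.2 equiv), ClCH2CH2Cl, 0 °C to rt; then aq. NaOH, 60 °C
Reagents that add atoms: N,N-dimethylformamide, CN(C)C=O; water, O
Why: Vilsmeier–Haack formylation (electrophilic aromatic substitution), in which the chloroiminium ion attacks the only free α-position (C-5) of the 2-alkylpyrrole and basic hydrolysis of iminium salt 9 releases the aldehyde.

**Compound list**
1 | 1H-pyrrole-2-carbaldehyde | O=Cc1ccc[nH]1 | starting material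
2 | but-3-en-1-ylmagnesium bromide | C=CCC[Mg]Br | starting material
3 | bis(bromomagnesium) salt of 1-(pyrrol-2-yl)pent-4-en-1-ol (N–MgBr and O–MgBr, formed in the flask) | C=CCCC(O[Mg]Br)c1cccn1[Mg]Br | intermediate
4 | 1-(1H-pyrrol-2-yl)pent-4-en-1-ol, racemic | C=CCCC(O)c1ccc[nH]1 | intermediate
5 | 2-(pent-4-en-1-ylidene)-2H-pyrrole (1-azafulvene, formed in the flask) | C=CCCC=C1C=CC=N1 | intermediate
6 | 2-(pent-4-en-1-yl)-1H-pyrrole | C=CCCCc1ccc[nH]1 | intermediate
7 | 1-iodotetradecane | CCCCCCCCCCCCCCI | starting material
8 | 2-nonadecyl-1H-pyrrole | CCCCCCCCCCCCCCCCCCCc1ccc[nH]1 | intermediate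
9 | N,N-dimethyl-1-(5-nonadecyl-1H-pyrrol-2-yl)methaniminium chloride (formed in the flask, counter-ion shown as chloride) | CCCCCCCCCCCCCCCCCCCc1ccc(C=[N+](C)C)[nH]1.[Cl-] | intermediate
10 | 5-nonadecyl-1H-pyrrole-2-carbaldehyde | CCCCCCCCCCCCCCCCCCCc1ccc(C=O)[nH]1 | target

Total step count: 4. Longest linear sequence: 4 steps (1 → 4 → 6 → 8 → 10).

**Steps most likely to fail**

Step 3. Nickel may migrate along the chain before coupling and give branched isomers, and the iodide may be reduced or the alkene simply hydrogenated instead of coupled. The fallback sets out from 6 and comes back at 8. Hydroboration of the terminal alkene with 9-BBN-H (THF, 0 °C to rt) should give 9-[5-(1H-pyrrol-2-yl)pentyl]-9-borabicyclo[3.3.1]nonane F1. This is coupled without isolation with 1-bromotetradecane under Pd(OAc)2/PCy3 and K3PO4·H2O in THF at rt (alkyl–alkyl Suzuki–Miyaura coupling), a two-electron transmetalation path with no metal hydride present.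

Step 2. The azafulvene may be attacked by a second pyrrole nucleus at its exocyclic carbon faster than hydride is delivered, which leads to oligomers. The fallback sets out from 4 and comes back at 6. Oxidation with activated MnO2 (CH2Cl2, rt) should give 1-(1H-pyrrol-2-yl)pent-4-en-1-one F2. Wolff–Kishner reduction (N2H4·H2O, KOH, diethylene glycol, 120 then 190 °C, under N2 to exclude diimide formation) then passes through 1-(1H-pyrrol-2-yl)pent-4-en-1-one hydrazone F3 and removes the oxygen by loss of dinitrogen, without an electrophilic azafulvene building up.

Step 4. The electrophile may attack a β-carbon, and the electron-rich ring may oligomerise under the acidic conditions. The fallback sets out from 8 and comes back at 10. N-Acylation with Boc2O/DMAP (MeCN, rt) should give tert-butyl 2-nonadecyl-1H-pyrrole-1-carboxylate F4. Deprotonation at the remaining α-carbon with LiTMP (THF, −78 °C) gives tert-butyl 2-lithio-5-nonadecyl-1H-pyrrole-1-carboxylate F5, and quenching with DMF gives tert-butyl 2-formyl-5-nonadecyl-1H-pyrrole-1-carboxylate F6. K2CO3 in MeOH (rt) then removes the carbamate from the acyl-activated nitrogen. The position of the formyl group is fixed here by directed metalation, not by electrophilic substitution.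

**Further compounds**
F1 | step 3 | 9-[5-(1H-pyrrol-2-yl)pentyl]-9-borabicyclo[3.3.1]nonane | C1CC2CCCC(C1)B2CCCCCc1ccc[nH]1
F2 | step 2 | 1-(1H-pyrrol-2-yl)pent-4-en-1-one | C=CCCC(=O)c1ccc[nH]1
F3 | step 2 | 1-(1H-pyrrol-2-yl)pent-4-en-1-one hydrazone | C=CCCC(=NN)c1ccc[nH]1
F4 | step 4 | tert-butyl 2-nonadecyl-1H-pyrrole-1-carboxylate | CCCCCCCCCCCCCCCCCCCc1cccn1C(=O)OC(C)(C)C
F5 | step 4 | tert-butyl 2-lithio-5-nonadecyl-1H-pyrrole-1-carboxylate | [Li]c1ccc(CCCCCCCCCCCCCCCCCCC)n1C(=O)OC(C)(C)C
F6 | step 4 | tert-butyl 2-formyl-5-nonadecyl-1H-pyrrole-1-carboxylate | CCCCCCCCCCCCCCCCCCCc1ccc(C=O)n1C(=O)OC(C)(C)C
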